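**Retrosynthetic overview**
1. Target 14 ⇐ hydrogenolysis of the five benzyl ethers of (2S,4S)-13 ⇐ separation of racemic cis-12 on a chiral stationary phase.
2. 12 ⇐ [4+2] hetero-Diels–Alder of o-quinone methide 11 with styrene 10; this makes O1–C2, C3–C4 and both stereocentres (cis) in one step.
3. 11 ⇐ benzhydrol 9 ⇐ magnesium-phenoxide ortho-hydroxyalkylation of 3-(benzyloxy)phenol 7 with aldehyde 6 (C4–C4a bond).
4. 6 ⇐ phloroglucinol 1 by C-acylation with 2, formylation and O-benzylation.
5. Ring order: the three benzene rings are bought; the pyran ring is the only ring built (step 5).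

Assumption: 7 and 10 are catalogue items, and since both stereocentres arise together from achiral partners, the cycloaddition fixes the cis relationship and the (2S,4S) enantiomer is then taken by chromatography on a chiral stationary phase (no chiral catalyst, reagent or auxiliary).

**Step 1**
Reactants: 1 phloroglucinol; 2 dodecanoyl chloride
Product: 3 1-(2,4,6-trihydroxyphenyl)dodecan-1-one
Conditions: AlCl3 (3 equiv), PhNO2, rt→60 °C; ice/aq HCl
Reagents that add atoms: none
Why: Friedel–Crafts acylation of the very electron-rich ring stops after one acyl group because the chelated ketone deactivates the ring.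

**Step 2**
Reactants: 3 1-(2,4,6-trihydroxyphenyl)dodecan-1-one
Product: 5 3-dodecanoyl-2,4,6-trihydroxybenzaldehyde, via aryl iminium chloride 4 (not isolated)
Conditions: POCl3 (1.1 equiv), DMF (1.2 equiv), EtOAc, 0 °C→rt; then H2O, 60 °C
Reagents that add atoms: N,N-dimethylformamide, CN(C)C=O (formyl carbon); water, O (formyl oxygen)
Why: Vilsmeier–Haack formylation with one equivalent of reagent attacks one of the two equivalent free ring positions, which are far more nucleophilic than the ketone side chain.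

**Step 3**
Reactants: 5 3-dodecanoyl-2,4,6-trihydroxybenzaldehyde
Product: 6 2,4,6-tris(benzyloxy)-3-dodecanoylbenzaldehyde
Conditions: BnBr (3.6 equiv), K2CO3 (4.5 equiv), Bu4NI (cat.), DMF, 60 °C
Reagents that add atoms: benzyl bromide, BrCc1ccccc1
Why: Williamson ether synthesis in a dipolar aprotic solvent favours O- over C-alkylation and caps all three phenols, so that only ring A can later form a quinone methide.

**Step 4**
Reactants: 7 3-(benzyloxy)phenol; 6 2,4,6-tris(benzyloxy)-3-dodecanoylbenzaldehyde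
Product: 9 1-[2,4,6-tris(benzyloxy)-3-{[4-(benzyloxy)-2-hydroxyphenyl](hydroxy)methyl}phenyl]dodecan-1-one (racemic), via bromomagnesium 3-(benzyloxy)phenoxide 8 (not isolated)
Conditions: EtMgBr (1.0 equiv), Et2O, 0 °C; solvent swap to toluene; 6, rt, 16 h; pH 7 buffer; quick filtration on Et3N-deactivated silica
Reagents that add atoms: none
Why: Casiraghi-type ortho-hydroxyalkylation, in which magnesium chelates phenoxide and aldehyde and delivers the C–C bond to the less hindered ortho carbon (para to OBn), while the doubly flanked ketone does not react; the carbinol centre is racemic and is erased in step 5.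

**Step 5**
Reactants: 9 the benzhydrol from step 4; 10 1-(benzyloxy)-4-ethenylbenzene
Product: 12 racemic cis-1-[2,4,6-tris(benzyloxy)-3-{7-(benzyloxy)-2-[4-(benzyloxy)phenyl]-3,4-dihydro-2H-chromen-4-yl}phenyl]dodecan-1-one (2S,4S plus 2R,4R), via o-quinone methide 11 (not isolated)
Conditions: (PhO)2P(O)OH (10 mol%), 10 (3 equiv), 4 Å MS, CH2Cl2, 0 °C→rt (40 °C if slow)
Reagents that add atoms: none
Why: Acid-promoted loss of water gives the E-configured o-quinone methide 11, which undergoes an inverse-electron-demand hetero-Diels–Alder reaction with the electron-rich styrene (CH2 to the methide carbon, benzylic carbon to oxygen) through the endo transition state, so the C2 and C4 aryl groups end up cis, as a racemate.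

**Step 6**
Reactants: 12 racemic cis pentabenzyl ether
Product: 13 1-[2,4,6-tris(benzyloxy)-3-{(2S,4S)-7-(benzyloxy)-2-[4-(benzyloxy)phenyl]-3,4-dihydro-2H-chromen-4-yl}phenyl]dodecan-1-one
Conditions: preparative HPLC on immobilised amylose tris(3,5-dimethylphenylcarbamate), hexane/i-PrOH
Reagents that add atoms: none
Why: Resolution of the racemate by chromatography on a chiral stationary phase changes no bond, and the fraction whose debenzylated sample matches the calculated ECD spectrum of the (2S,4S) structure is carried on.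

**Step 7**
Reactants: 13 (2S,4S) pentabenzyl ether
Product: 14 1-{2,4,6-trihydroxy-3-[(2S,4S)-7-hydroxy-2-(4-hydroxyphenyl)-3,4-dihydro-2H-chromen-4-yl]phenyl}dodecan-1-one (target)
Conditions: H2 (1 atm), Pd/C (10 wt%), EtOAc/MeOH 1:1, rt
Reagents that add atoms: none
Why: Catalytic hydrogenolysis cleaves the five benzyl aryl ethers under neutral conditions that leave the ring C2–O bond, the chelated aryl ketone and both stereocentres untouched.

**Compound list**
1 | phloroglucinol (benzene-1,3,5-triol) | Oc1cc(O)cc(O)c1 | starting material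
2 | dodecanoyl chloride | CCCCCCCCCCCC(=O)Cl | starting material
3 | 1-(2,4,6-trihydroxyphenyl)dodecan-1-one | CCCCCCCCCCCC(=O)c1c(O)cc(O)cc1O | intermediate
4 | [(3-dodecanoyl-2,4,6-trihydroxyphenyl)methylidene]dimethyliminium chloride | CCCCCCCCCCCC(=O)c1c(O)cc(O)c(C=[N+](C)C)c1O.[Cl-] | intermediate (not isolated)
5 | 3-dodecanoyl-2,4,6-trihydroxybenzaldehyde | CCCCCCCCCCCC(=O)c1c(O)cc(O)c(C=O)c1O | intermediate
6 | 2,4,6-tris(benzyloxy)-3-dodecanoylbenzaldehyde | CCCCCCCCCCCC(=O)c1c(OCc2ccccc2)cc(OCc2ccccc2)c(C=O)c1OCc1ccccc1 | intermediate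
7 | 3-(benzyloxy)phenol | Oc1cccc(OCc2ccccc2)c1 | starting material
8 | bromomagnesium 3-(benzyloxy)phenoxide | Br[Mg]Oc1cccc(OCc2ccccc2)c1 | intermediate (not isolated)
9 | 1-[2,4,6-tris(benzyloxy)-3-{[4-(benzyloxy)-2-hydroxyphenyl](hydroxy)methyl}phenyl]dodecan-1-one, racemic at the carbinol carbon | CCCCCCCCCCCC(=O)c1c(OCc2ccccc2)cc(OCc2ccccc2)c(C(O)c2ccc(OCc3ccccc3)cc2O)c1OCc1ccccc1 | intermediate
10 | 1-(benzyloxy)-4-ethenylbenzene (4-benzyloxystyrene) | C=Cc1ccc(OCc2ccccc2)cc1 | starting material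
11 | (6E)-3-(benzyloxy)-6-{[2,4,6-tris(benzyloxy)-3-dodecanoylphenyl]methylidene}cyclohexa-2,4-dien-1-one | CCCCCCCCCCCC(=O)c1c(OCc2ccccc2)cc(OCc2ccccc2)c(/C=C2\C=CC(OCc3ccccc3)=CC2=O)c1OCc1ccccc1 | intermediate (not isolated)
12 | racemic 2,4-cis pentabenzyl ether, 1:1 (2S,4S) and (2R,4R) | CCCCCCCCCCCC(=O)c1c(OCc2ccccc2)cc(OCc2ccccc2)c([C@H]2C[C@@H](c3ccc(OCc4ccccc4)cc3)Oc3cc(OCc4ccccc4)ccc32)c1OCc1ccccc1.CCCCCCCCCCCC(=O)c1c(OCc2ccccc2)cc(OCc2ccccc2)c([C@@H]2C[C@H](c3ccc(OCc4ccccc4)cc3)Oc3cc(OCc4ccccc4)ccc32)c1OCc1ccccc1 | intermediate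
13 | 1-[2,4,6-tris(benzyloxy)-3-{(2S,4S)-7-(benzyloxy)-2-[4-(benzyloxy)phenyl]-3,4-dihydro-2H-chromen-4-yl}phenyl]dodecan-1-one | CCCCCCCCCCCC(=O)c1c(OCc2ccccc2)cc(OCc2ccccc2)c([C@H]2C[C@@H](c3ccc(OCc4ccccc4)cc3)Oc3cc(OCc4ccccc4)ccc32)c1OCc1ccccc1 | intermediate
14 | 1-{2,4,6-trihydroxy-3-[(2S,4S)-7-hydroxy-2-(4-hydroxyphenyl)-3,4-dihydro-2H-chromen-4-yl]phenyl}dodecan-1-one | CCCCCCCCCCCC(=O)c1c(O)cc(O)c([C@H]2C[C@@H](c3ccc(O)cc3)Oc3cc(O)ccc32)c1O | target

**Totals:** 7 steps; longest linear sequence 7 (1 → 3 → 5 → 6 → 9 → 12 → 13 → 14).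

**Steps most likely to fail, with fallbacks**

Step 5 (cycloaddition at a methide carbon carrying a doubly ortho-substituted aryl group). If the styrene does not add to 11, the pyran ring is built first on an unhindered quinone-methide-type partner and the acylphloroglucinol is attached afterwards. The fallback sets out from 10 and 3. 4-(Benzyloxy)-2-hydroxybenzaldehyde F1 with HC(OMe)3 and catalytic TfOH (CH2Cl2, 0 °C) gives 4-(benzyloxy)-2-(dimethoxymethyl)phenol F2 in the flask. F2 loses methanol under the same acid and adds to 10 in a [4+2] sense to give racemic 7-(benzyloxy)-2-[4-(benzyloxy)phenyl]-4-methoxy-3,4-dihydro-2H-chromene F3. BF3·OEt2 (MeCN, −20 °C) then ionises F3 at C4, and the free ring carbon of 3 (used in excess) captures the cation in a Friedel–Crafts alkylation. Separation from the 2,4-trans isomer gives racemic cis-1-[3-{7-(benzyloxy)-2-[4-(benzyloxy)phenyl]-3,4-dihydro-2H-chromen-4-yl}-2,4,6-trihydroxyphenyl]dodecan-1-one F4. Chromatography on the same type of chiral column gives the (2S,4S) enantiomer F5, and H2 with Pd/C removes its two benzyl groups, coming back to the route at 14.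

Step 4 (magnesium phenoxide against a hindered, electron-rich aldehyde, and a benzhydrol that ionises easily). If the addition stalls or 9 cannot be handled, phenol and aldehyde are tied together through boron instead. The fallback sets out from 6 and 7. PhB(OH)2 and catalytic propanoic acid in refluxing toluene with removal of water give the cyclic boronate 1-[2,4,6-tris(benzyloxy)-3-[7-(benzyloxy)-2-phenyl-4H-1,3,2-benzodioxaborinin-4-yl]phenyl]dodecan-1-one F6, a chromatographable stand-in for 9. Warmed with 10 and catalytic BF3·OEt2 (or heated alone to about 150 °C), F6 releases phenylboronic acid, forms 11 and gives the cycloadduct, so the route is re-entered at 12 without isolating 9.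

Step 3 (exhaustive O-benzylation of a phenol chelated by two carbonyl groups, with competing C-benzylation). If this is poor, the order of events is reversed. The fallback sets out from 3. BnBr and K2CO3 in DMF at 60 °C give 1-[2,4,6-tris(benzyloxy)phenyl]dodecan-1-one F7, a well-behaved alkylation of singly chelated phenols. Vilsmeier–Haack formylation of F7 (POCl3, DMF, 0→50 °C) at one of its two equivalent ring positions proceeds through {[2,4,6-tris(benzyloxy)-3-dodecanoylphenyl]methylidene}dimethyliminium chloride F8, which water hydrolyses, coming back to the route at 6 and bypassing 4 and 5.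

**Further compounds**
F1 | step 5 | 4-(benzyloxy)-2-hydroxybenzaldehyde | O=Cc1ccc(OCc2ccccc2)cc1O
F2 | step 5 | 4-(benzyloxy)-2-(dimethoxymethyl)phenol | COC(OC)c1ccc(OCc2ccccc2)cc1O
F3 | step 5 | 7-(benzyloxy)-2-[4-(benzyloxy)phenyl]-4-methoxy-3,4-dihydro-2H-chromene, racemic, both C4 epimers | COC1CC(c2ccc(OCc3ccccc3)cc2)Oc2cc(OCc3ccccc3)ccc21
F4 | step 5 | racemic 2,4-cis 1-[3-{7-(benzyloxy)-2-[4-(benzyloxy)phenyl]-3,4-dihydro-2H-chromen-4-yl}-2,4,6-trihydroxyphenyl]dodecan-1-one, 1:1 (2S,4S) and (2R,4R) | CCCCCCCCCCCC(=O)c1c(O)cc(O)c([C@H]2C[C@@H](c3ccc(OCc4ccccc4)cc3)Oc3cc(OCc4ccccc4)ccc32)c1O.CCCCCCCCCCCC(=O)c1c(O)cc(O)c([C@@H]2C[C@H](c3ccc(OCc4ccccc4)cc3)Oc3cc(OCc4ccccc4)ccc32)c1O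
F5 | step 5 | 1-[3-{(2S,4S)-7-(benzyloxy)-2-[4-(benzyloxy)phenyl]-3,4-dihydro-2H-chromen-4-yl}-2,4,6-trihydroxyphenyl]dodecan-1-one | CCCCCCCCCCCC(=O)c1c(O)cc(O)c([C@H]2C[C@@H](c3ccc(OCc4ccccc4)cc3)Oc3cc(OCc4ccccc4)ccc32)c1O
F6 | step 4 | 1-[2,4,6-tris(benzyloxy)-3-[7-(benzyloxy)-2-phenyl-4H-1,3,2-benzodioxaborinin-4-yl]phenyl]dodecan-1-one, racemic | CCCCCCCCCCCC(=O)c1c(OCc2ccccc2)cc(OCc2ccccc2)c(C2OB(c3ccccc3)Oc3cc(OCc4ccccc4)ccc32)c1OCc1ccccc1
F7 | step 3 | 1-[2,4,6-tris(benzyloxy)phenyl]dodecan-1-one | CCCCCCCCCCCC(=O)c1c(OCc2ccccc2)cc(OCc2ccccc2)cc1OCc1ccccc1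
F8 | step 3 | {[2,4,6-tris(benzyloxy)-3-dodecanoylphenyl]methylidene}dimethyliminium chloride | CCCCCCCCCCCC(=O)c1c(OCc2ccccc2)cc(OCc2ccccc2)c(C=[N+](C)C)c1OCc1ccccc1.[Cl-]
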